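## Structural features

The target is a linear trimer of three (−)-epicatechin 3-O-gallate units. Each unit is a 2-arylchroman (fused rings A and C, catechol ring B on C2) whose C3 oxygen carries a 3,4,5-trihydroxybenzoyl group. The upper unit U is bonded through C4 to C6 of the middle unit M, and M through C4 to C8 of the lower unit L; both interflavan bonds are β, trans to the neighbouring C3 ester. There are eight stereocentres: contiguous triads C2–C3–C4 in U and in M (2,3-cis, 3,4-trans) and the pair C2–C3 in L, with every C2 aryl and C3 oxygen on the α face. Fragile features are twenty-one free phenols (oxidation-prone catechol and pyrogallol rings), three secondary esters that cleave or migrate under base, C2 centres that epimerise under base, and two doubly benzylic C4–aryl bonds that ionise under acid. The real difficulty is ring A of M, a pentasubstituted phloroglucinol: O1, O5 and O7 must be told apart, and U must sit on C6 and not on the more nucleophilic C8, while C4a carries C4. Once ring A is made de novo, the cis,trans triad of ring C of M can no longer come from the chiral pool. The key step builds the six carbons of ring A of M (C4a, C5, C6, C7, C8, C8a) from a cyclobutenone that already carries U and O7 and a siloxyalkyne that carries O5 and the future C4, so the 4→6 connection and the identity of each oxygen are fixed by the precursors.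

## Logic of the disconnections

**29 ⇒ 28 ⇒ 27.** Twenty O–CH2Ph bonds and one O–Si bond are cut. All phenols are unveiled at the very end under neutral conditions, so every earlier step runs on lipophilic, oxidation-stable material. The forward steps must spare three esters, the benzylic C2–O1 bonds and both interflavan bonds, and the desilylation must not be basic.

**27 ⇒ 26 + 4.** The C4(M)–C8(L) bond is cut, because it can be formed by the most dependable reaction of flavan chemistry: capture of a C4 cation, bridged by the C3 ester, by a phloroglucinol ring. L then comes intact from the chiral pool as 4, and C4 of M is set by the substrate. The forward step needs β attack, C8 rather than C6 of 4, survival of the U–M bond, and suppression of self-condensation.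

**26 ⇒ 21 + 24.** C3–C4 and O1–C2 of ring C of M are cut. 21 holds a phenol ortho to an acetal carbon, a latent ortho-quinone methide, and 24 delivers C2, C3, ring B and the gallate in one event. The C4 oxygen is kept as the leaving group for the next bond. The forward step needs styrene-type regiochemistry, suprafacial addition (2,3-cis) and face selection by a chiral acid.

**21 ⇒ 13 + 16 (key).** C4a–C8a, C5–C6 and C8–C8a are cut. Ring A of M falls into a four-carbon and a two-carbon piece, each carrying its own oxygen, so the 6-versus-8 question never arises. The forward step needs a neutral thermal cascade that U tolerates and a single orientation of the ketene–alkyne union.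

**13 ⇒ 12 ⇒ 10 ⇒ 6 + 9.** The O–benzyl bond is cut first, then the two ring bonds of the cyclobutenone made by a ketene [2+2], then the C4(U)–C(sp) bond. The symmetrical enol 12 can give only one O-benzyl ether. The C4–alkyne bond must form trans to the C3 ester of 6.

**16 ⇒ 14; 9 ⇒ 7; 24 ⇒ 23 + 3; 23 ⇒ 22.** These are one- or two-step preparations of the small partners from commercial materials. The only stereochemical demand is the Z geometry of 24.

**6 ⇒ 5 ⇒ 2 ⇒ 1 and 4 ⇒ 2 + 3.** The O3–acyl bonds, the C4–O bond and four O–benzyl bonds are cut. Both U and L trace back to 1, which supplies four of the eight stereocentres. The oxidation at C4 must be β-selective and the benzylation must not epimerise C2.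

## Other disconnections considered

**Alternative 1:** Ring C of M is cut at C4–C4a and O1–C2, so that it first appears as a lactone. In the forward step the symmetrical phenol A2 (U para to the hydroxyl, flanked by two benzyloxy groups) would add through an ortho carbon to the β-carbon of the L-derived unsaturated acyl pyrazole A3 under Sc(OTf)3 and a chiral pybox ligand. The phenol would then displace the pyrazole to give the 4-aryl-3,4-dihydrocoumarin A1.
- In favour: C4 of M and the M–L bond are made in one catalytic step of a well-studied type; the two ortho positions of A2 are equivalent; nothing strongly acidic touches the U–M bond.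
- Against: A1 lacks the C2 aryl group and the C3 oxygen, so a relay of several steps must set two more stereocentres from C4 alone. Three galloylations come late because U and L carry silyl ethers. A2 must itself be made by substitution of a phloroglucinol ring by the U cation, where attack ortho to the hydroxyl competes.
- Comparison: on mechanism its key step is the better one (closer analogy than a benzannulation of a 3-alkoxycyclobutenone), and it is the equal of the chosen plan in convergence. On structure the chosen plan is stronger, because the place of U on ring A is fixed by bond construction. On step economy the chosen plan is shorter after its key step (four steps against an estimated eight to ten).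

**Alternative 2:** U is assembled last by cutting C4–C4a, C3–C4 and O1–C2 of its ring C. The pieces are 3,5-bis(benzyloxy)phenol A6, the enol ester 24 and the aldehyde A5, a chiral-pool M–L dimer with a formyl group on C6 and bromine on C8 of M. A chiral phosphoric acid would condense A5 with A6 to an ortho-quinone methide, which would add 24 to give A4, the perbenzylated target with bromine at C8 of M.
- In favour: M and L both come from 1 and are joined by the established 4→8 coupling; the 6-position is secured by the blocking bromine, which the final hydrogenolysis removes; A6 is symmetrical; no ring is built from small-ring precursors.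
- Against: the cycloaddition must create three contiguous stereocentres of U, including the trans relation at C4, against a very large chiral substituent on the methide carbon. C6 formylation of a hindered brominated ring is needed. The dienophile is the same untested one as in step 13.
- Comparison: Alternative 2 is the better on step economy and on reliance on known chemistry before its key step, and the equal of the chosen plan in how securely the 6-position is defined. The chosen plan asks less of its cycloaddition (two centres; C4 is left to the cation coupling) but has two unprecedented steps where Alternative 2 has one.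

**Alternative 3:** Ring C of M is cut at O1–C2 and at the C3–O bond, leading back to the (Z)-cinnamyl phenol silyl ether A8. A Shi-type chiral ketone with KHSO5 would epoxidise the alkene of A8; Bu4NF and camphorsulfonic acid would then free the ring A phenol, which opens the epoxide at benzylic C2 to give A7, the perbenzylated trimer with a free C3 hydroxyl on M.
- In favour: each event is of a known type; anti opening of a cis-epoxide gives the 2,3-cis ring; C4 is already in place and helps to direct the oxidant; the free hydroxyl of A7 allows a clean late galloylation.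
- Against: A8 needs its own answer to the ring A pattern and to C4 bearing L. Dioxirane epoxidation of cis-alkenes is less selective than that of trans-alkenes. The electron-rich epoxide may open by an ionic path and lose the cis relation. One more step (galloylation) follows.
- Comparison: on mechanistic security of the ring C closure Alternative 3 is the better, and its logic is used below as the fallback for step 13. It is the equal of the chosen plan on the M–L bond only if C4 can be set by conjugate addition. On structure it leaves the 4→6 problem open, which the chosen key step solves, and on step economy it is longer.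

Key step: step 10

**Remark on the structures.** Every SMILES below was rebuilt from the target and checked for ring size, substitution and configuration. 13, 16 and 21 are consistent with the benzannulation mechanism, and no correction of connectivity or configuration was needed.

**Remark on design.**
- The acetal of 21 is not hydrolysed; it serves directly as the ortho-quinone methide precursor in step 13.
- L is introduced last by cation coupling (step 14), so no C8 boronate of L is needed and the cycloaddition sets only two stereocentres.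
- 26 forms as C4 epimers, which converge in step 14.
- The silyl group is removed, not exchanged.
- The benzannulation uses excess 16 and no basic work-up, to protect the gallate of U.

**Assumptions.** 3, 7, 14 and 22 are taken as commercial. In alternative 1 the pyrazole is taken as 3,5-dimethylpyrazole, and in A8 the silyl group as tert-butyldimethylsilyl.

**Naming convention.** "U-4β-yl" is the 5,7,3',4'-tetra-O-benzyl-3-O-[3,4,5-tris(benzyloxy)benzoyl]epicatechin-4-yl group (2α-aryl, 3α-acyloxy as in 1), bonded through C4 on the β face, trans to the C3 ester.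

## Route

Step 1
Reactants: 1 (−)-epicatechin
Product: 2 5,7,3',4'-tetra-O-benzyl-(−)-epicatechin
Conditions: BnBr (4.4 equiv), K2CO3, DMF, 0 °C → rt
Reagents that add atoms: benzyl bromide, BrCc1ccccc1
Why: Williamson etherification of the four phenols, which are far more acidic than the C3 alcohol; the mild carbonate base avoids ring-opening epimerisation at C2, so both stereocentres of 1 are carried over.

Step 2
Reactants: 2 5,7,3',4'-tetra-O-benzyl-(−)-epicatechin; 3 3,4,5-tris(benzyloxy)benzoic acid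
Product: 4 5,7,3',4'-tetra-O-benzyl-(−)-epicatechin 3-O-[3,4,5-tris(benzyloxy)benzoate] (unit L)
Conditions: DCC, DMAP (cat.), CH2Cl2, rt
Reagents that add atoms: none
Why: Steglich esterification of the secondary C3 alcohol; no stereocentre is touched.

Step 3
Reactants: 2 5,7,3',4'-tetra-O-benzyl-(−)-epicatechin
Product: 5 4β-(2-ethoxyethoxy)-5,7,3',4'-tetra-O-benzyl-(−)-epicatechin
Conditions: DDQ, 2-ethoxyethanol, CH2Cl2, rt
Reagents that add atoms: 2-ethoxyethanol, CCOCCO
Why: Benzylic oxidation by hydride abstraction at C4 gives a cation stabilised by ring A, which the alcohol should trap on the β face, trans to the C3 hydroxyl; this is an established way to C4-activated flavans.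

Step 4
Reactants: 5 4β-(2-ethoxyethoxy)-5,7,3',4'-tetra-O-benzyl-(−)-epicatechin; 3 3,4,5-tris(benzyloxy)benzoic acid
Product: 6 4β-(2-ethoxyethoxy)-5,7,3',4'-tetra-O-benzyl-(−)-epicatechin 3-O-[3,4,5-tris(benzyloxy)benzoate] (electrophilic unit U)
Conditions: DCC, DMAP, CH2Cl2, rt
Reagents that add atoms: none
Why: Steglich esterification; the C3 ester is the gallate of the target and later acts as participating group at C4.

Step 5
Reactants: 7 ethoxyacetylene
Product: 9 tributyl(ethoxyethynyl)stannane, via lithium ethoxyacetylide 8 (not isolated)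
Conditions: n-BuLi, THF, −78 °C; Bu3SnCl, −78 °C → rt
Reagents that add atoms: tributyltin chloride, CCCC[Sn](Cl)(CCCC)CCCC
Why: Deprotonation of the terminal alkyne and stannylation of the acetylide at carbon.

Step 6
Reactants: 6 4β-(2-ethoxyethoxy)-5,7,3',4'-tetra-O-benzyl-(−)-epicatechin 3-O-[3,4,5-tris(benzyloxy)benzoate]; 9 tributyl(ethoxyethynyl)stannane
Product: 10 4β-(ethoxyethynyl)-5,7,3',4'-tetra-O-benzyl-(−)-epicatechin 3-O-[3,4,5-tris(benzyloxy)benzoate]
Conditions: TMSOTf (0.3 equiv), 9 (2.5 equiv), CH2Cl2, −78 → −40 °C; aq. KF work-up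
Reagents that add atoms: none
Why: Lewis-acid ionisation of the C4 ether gives the C4 cation, bridged on the α face by the C3 ester carbonyl; ipso attack of the tin-bearing alkyne carbon (β to the ethoxy oxygen) from the β face and loss of tin should give the 3,4-trans alkynyl ether, an SN1 alkynylation of a benzylic ether by an alkynylstannane.

Step 7
Reactants: 10 4β-(ethoxyethynyl)-5,7,3',4'-tetra-O-benzyl-(−)-epicatechin 3-O-[3,4,5-tris(benzyloxy)benzoate]
Product: 12 3-hydroxy-2-(U-4β-yl)cyclobut-2-enone, via 3-ethoxy-2-(U-4β-yl)cyclobut-2-enone 11 (not isolated)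
Conditions: ketene (excess, from a ketene generator), CH2Cl2, 0 °C → rt; then 1 M HCl, THF, rt
Reagents that add atoms: ketene, C=C=O; water, O
Why: [2+2] cycloaddition of ketene with the ynol ether (carbonyl carbon to the U-bearing alkyne carbon) gives the 3-ethoxycyclobutenone; mild acid hydrolysis of this vinylogous ester gives the symmetrical 2-substituted cyclobutane-1,3-dione as its enol, with C4 of U untouched.

Step 8
Reactants: 12 3-hydroxy-2-(U-4β-yl)cyclobut-2-enone
Product: 13 3-benzyloxy-2-(U-4β-yl)cyclobut-2-enone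
Conditions: BnOH, PPh3, DIAD, THF, 0 °C → rt
Reagents that add atoms: benzyl alcohol, OCc1ccccc1
Why: Mitsunobu O-alkylation of the strongly acidic enol; the two enol oxygens are equivalent by tautomerism, so only one O-benzyl ether can form, and the neutral conditions spare the esters.

Step 9
Reactants: 14 methyl dimethoxyacetate
Product: 16 3,3-dimethoxy-1-(triisopropylsilyloxy)prop-1-yne, via lithium 3,3-dimethoxyprop-1-yn-1-olate 15 (not isolated)
Conditions: CH2Br2, lithium 2,2,6,6-tetramethylpiperidide, THF, −78 °C; n-BuLi, −78 → 0 °C; TIPSCl, −78 °C → rt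
Reagents that add atoms: dibromomethane, BrCBr; chlorotriisopropylsilane, CC(C)[Si](Cl)(C(C)C)C(C)C
Why: Kowalski ester homologation: the dibromomethyl ketone enolate undergoes bromine–lithium exchange and 1,2-shift to the ynolate, which is silylated on oxygen to the stable triisopropylsilyl ynol ether.

Step 10
Reactants: 13 3-benzyloxy-2-(U-4β-yl)cyclobut-2-enone; 16 3,3-dimethoxy-1-(triisopropylsilyloxy)prop-1-yne
Product: 21 5-benzyloxy-2-(dimethoxymethyl)-3-(triisopropylsilyloxy)-4-(U-4β-yl)phenol, via vinylketene 17 (not isolated), via vinylcyclobutenone 18 (not isolated), via dienylketene 19 (not isolated), via cyclohexadienone 20 (not isolated)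
Conditions: 16 (1.5 equiv), toluene (degassed, base-washed glass), 80 → 110 °C
Reagents that add atoms: none
Why: Proposed new method: the closest known reaction type is the thermal benzannulation of alkyl- or aryl-substituted cyclobutenones with siloxyalkynes, which gives resorcinol monosilyl ethers; what is new is a 3-alkoxycyclobutenone with a secondary benzylic substituent at C2, which should extend the same cascade to a fully differentiated phloroglucinol. Reversible 4π electrocyclic opening of 13 (cleavage of C1–C4) gives vinylketene 17, whose electrophilic ketene carbon bonds to the acetal-bearing carbon of 16 (the nucleophilic alkyne carbon remote from oxygen) while the U-bearing carbon bonds to the siloxy carbon, giving 18 in a [2+2] whose orientation is dictated by the polarity of both partners. A second 4π opening gives dienylketene 19, and the only new ring, ring A of M, closes by 6π electrocyclisation of the ketene carbon onto the terminal methylene (20), followed by tautomerisation to 21. The ketene carbonyl thus becomes the single free hydroxyl (future O1) between C8–H and the alkyne-derived C4a, the siloxy oxygen becomes O5 and the benzyloxy oxygen O7, with U between them at C6; C4a–C8a and C5–C6 are new bonds and C8–C8a is re-formed. No stereocentre is created (the quaternary carbon of 18 is lost on ring opening), and the three stereocentres of U lie outside the reacting π system and meet neither acid nor base. The selectivities required are the orientation of the ketene–alkyne union (secured by the oxygen donor of 16), the productive geometry of 19 (both ring openings are reversible and only the isomer with the vinyl group cis to the ketene can cyclise) and chemoselectivity against acylation of the product phenol by 17 (excess 16 and gradual heating keep 17 at low concentration).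

Step 11
Reactants: 22 3,4-bis(benzyloxy)benzaldehyde
Product: 23 1,2-bis(benzyloxy)-4-ethynylbenzene
Conditions: dimethyl (1-diazo-2-oxopropyl)phosphonate, K2CO3, MeOH, rt
Reagents that add atoms: dimethyl (1-diazo-2-oxopropyl)phosphonate, COP(=O)(OC)C(=[N+]=[N-])C(C)=O
Why: Ohira–Bestmann homologation of the aldehyde to the terminal alkyne under mild base.

Step 12
Reactants: 23 1,2-bis(benzyloxy)-4-ethynylbenzene; 3 3,4,5-tris(benzyloxy)benzoic acid
Product: 24 (Z)-2-[3,4-bis(benzyloxy)phenyl]ethenyl 3,4,5-tris(benzyloxy)benzoate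
Conditions: Ru(η3-methallyl)2(dppb) (2 mol %), toluene, 65 °C
Reagents that add atoms: none
Why: Ruthenium-catalysed anti-Markovnikov addition of a carboxylic acid to a terminal alkyne through a vinylidene complex, a known route to (Z)-enol esters; the Z geometry results from addition of the carboxylate to the vinylidene carbon.

Step 13
Reactants: 21 5-benzyloxy-2-(dimethoxymethyl)-3-(triisopropylsilyloxy)-4-(U-4β-yl)phenol; 24 (Z)-2-[3,4-bis(benzyloxy)phenyl]ethenyl 3,4,5-tris(benzyloxy)benzoate
Product: 26 2α-[3,4-bis(benzyloxy)phenyl]-7-benzyloxy-4-methoxy-5-(triisopropylsilyloxy)-6-(U-4β-yl)chroman-3α-yl 3,4,5-tris(benzyloxy)benzoate (C4 epimers), via ortho-quinone methide 25 (not isolated)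
Conditions: 3,3'-bis(2,4,6-triisopropylphenyl)-BINOL N-triflylphosphoramide (10 mol %; the enantiomer matched to the 2α,3α product), 24 (2 equiv), 3 Å MS, CH2Cl2, −40 → 0 °C
Reagents that add atoms: none
Why: Proposed new method: the closest known reaction types are the acid-promoted [4+2] cycloadditions of ortho-quinone methides, and of the oxocarbenium ions released from salicylaldehyde acetals, with electron-rich styrenes (giving 2-aryl-4-alkoxychromans), and the chiral-phosphate-controlled cycloadditions of ortho-quinone methides; new are the β-acyloxystyrene dienophile and catalyst control of absolute configuration on this substrate. The acid ionises the acetal of 21, assisted by the ortho hydroxyl, to 25 (or its O-protonated form paired with the chiral anion); the p-benzyloxyphenyl group of 24 polarises the alkene like a styrene, so the ester-bearing carbon bonds to C4 and the developing benzylic cation is captured by O1, and suprafacial addition to the (Z)-alkene gives the 2,3-cis ring with the gallate already on O3. The chiral anion is to select the alkene face that gives the 2α-aryl-3α-acyloxy (epicatechin) configuration; the C4 methoxy configuration is immaterial because C4 is re-ionised in step 14, and the acetal should ionise far more readily than the product ether, which protects 26.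

Step 14
Reactants: 26 2α-[3,4-bis(benzyloxy)phenyl]-7-benzyloxy-4-methoxy-5-(triisopropylsilyloxy)-6-(U-4β-yl)chroman-3α-yl 3,4,5-tris(benzyloxy)benzoate; 4 5,7,3',4'-tetra-O-benzyl-(−)-epicatechin 3-O-[3,4,5-tris(benzyloxy)benzoate]
Product: 27 protected trimer U-(4β→6)-M-(4β→8)-L carrying twenty benzyl ethers and the 5-O-triisopropylsilyl group on M
Conditions: TMSOTf (0.5 equiv), 4 (4 equiv), CH2Cl2, −78 → −40 °C; Et3N quench
Reagents that add atoms: none
Why: Lewis-acid ionisation of the C4 methyl ether (either epimer) gives the C4 cation of M, bridged on the α face by the C3 gallate carbonyl; C8 of 4, the most nucleophilic and least hindered ring A position, should attack from the β face and set C4 of M trans to the C3 ester, the standard flavan-4-yl cation arylation for 4→8 bonds. Excess 4 outcompetes the free ring A positions of 26.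

Step 15
Reactants: 27 protected trimer carrying the 5-O-triisopropylsilyl group on M
Product: 28 icosa-O-benzyl trimer with free 5-hydroxyl on M
Conditions: Bu4NF, AcOH, THF, 0 °C
Reagents that add atoms: none
Why: Fluoride cleaves the aryl silyl ether; buffering with acetic acid keeps the medium non-basic, so no C2 epimerisation or acyl transfer is expected.

Step 16
Reactants: 28 icosa-O-benzyl trimer with free 5-hydroxyl on M
Product: 29 epicatechin 3-O-gallate-(4β→6)-epicatechin 3-O-gallate-(4β→8)-epicatechin 3-O-gallate (CNP0183218.1)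
Conditions: H2 (1 atm), Pd(OH)2/C, THF–MeOH–H2O, rt
Reagents that add atoms: none
Why: Global hydrogenolysis of the twenty benzyl ethers under neutral conditions, the usual last step for galloylated procyanidins; esters, interflavan bonds and all eight stereocentres are not affected.

## Compound list

1 | (−)-epicatechin, (2R,3R) | O[C@@H]1Cc2c(O)cc(O)cc2O[C@@H]1c1ccc(O)c(O)c1 | starting material

2 | 5,7,3',4'-tetra-O-benzyl-(−)-epicatechin, (2R,3R) | O[C@@H]1Cc2c(OCc5ccccc5)cc(OCc5ccccc5)cc2O[C@@H]1c1ccc(OCc5ccccc5)c(OCc5ccccc5)c1 | intermediate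

3 | 3,4,5-tris(benzyloxy)benzoic acid | OC(=O)c1cc(OCc5ccccc5)c(OCc5ccccc5)c(OCc5ccccc5)c1 | starting material

4 | 5,7,3',4'-tetra-O-benzyl-(−)-epicatechin 3-O-[3,4,5-tris(benzyloxy)benzoate], (2R,3R), unit L | O=C(O[C@@H]1Cc2c(OCc5ccccc5)cc(OCc5ccccc5)cc2O[C@@H]1c1ccc(OCc5ccccc5)c(OCc5ccccc5)c1)c1cc(OCc5ccccc5)c(OCc5ccccc5)c(OCc5ccccc5)c1 | intermediate

5 | 4β-(2-ethoxyethoxy)-5,7,3',4'-tetra-O-benzyl-(−)-epicatechin (2,3-cis, 3,4-trans) | O[C@@H]1[C@@H](OCCOCC)c2c(OCc5ccccc5)cc(OCc5ccccc5)cc2O[C@@H]1c1ccc(OCc5ccccc5)c(OCc5ccccc5)c1 | intermediate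

6 | 4β-(2-ethoxyethoxy)-5,7,3',4'-tetra-O-benzyl-(−)-epicatechin 3-O-[3,4,5-tris(benzyloxy)benzoate], electrophilic unit U | O=C(O[C@@H]1[C@@H](OCCOCC)c2c(OCc5ccccc5)cc(OCc5ccccc5)cc2O[C@@H]1c1ccc(OCc5ccccc5)c(OCc5ccccc5)c1)c1cc(OCc5ccccc5)c(OCc5ccccc5)c(OCc5ccccc5)c1 | intermediate

7 | ethoxyacetylene | CCOC#C | starting material

8 | lithium ethoxyacetylide | [Li]C#COCC | intermediate (not isolated)

9 | tributyl(ethoxyethynyl)stannane | CCCC[Sn](CCCC)(CCCC)C#COCC | intermediate

10 | 4β-(ethoxyethynyl)-5,7,3',4'-tetra-O-benzyl-(−)-epicatechin 3-O-[3,4,5-tris(benzyloxy)benzoate] | O=C(O[C@@H]1[C@@H](C#COCC)c2c(OCc5ccccc5)cc(OCc5ccccc5)cc2O[C@@H]1c1ccc(OCc5ccccc5)c(OCc5ccccc5)c1)c1cc(OCc5ccccc5)c(OCc5ccccc5)c(OCc5ccccc5)c1 | intermediate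

11 | 3-ethoxy-2-(U-4β-yl)cyclobut-2-enone | O=C(O[C@@H]1[C@@H](C2=C(OCC)CC2=O)c2c(OCc5ccccc5)cc(OCc5ccccc5)cc2O[C@@H]1c1ccc(OCc5ccccc5)c(OCc5ccccc5)c1)c1cc(OCc5ccccc5)c(OCc5ccccc5)c(OCc5ccccc5)c1 | intermediate (not isolated)

12 | 3-hydroxy-2-(U-4β-yl)cyclobut-2-enone (enol of the 2-substituted cyclobutane-1,3-dione) | O=C(O[C@@H]1[C@@H](C2=C(O)CC2=O)c2c(OCc5ccccc5)cc(OCc5ccccc5)cc2O[C@@H]1c1ccc(OCc5ccccc5)c(OCc5ccccc5)c1)c1cc(OCc5ccccc5)c(OCc5ccccc5)c(OCc5ccccc5)c1 | intermediate

13 | 3-benzyloxy-2-(U-4β-yl)cyclobut-2-enone | O=C(O[C@@H]1[C@@H](C2=C(OCc5ccccc5)CC2=O)c2c(OCc5ccccc5)cc(OCc5ccccc5)cc2O[C@@H]1c1ccc(OCc5ccccc5)c(OCc5ccccc5)c1)c1cc(OCc5ccccc5)c(OCc5ccccc5)c(OCc5ccccc5)c1 | intermediate (key-step precursor)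

14 | methyl dimethoxyacetate | COC(OC)C(=O)OC | starting material

15 | lithium 3,3-dimethoxyprop-1-yn-1-olate | COC(OC)C#CO[Li] | intermediate (not isolated)

16 | 3,3-dimethoxy-1-(triisopropylsilyloxy)prop-1-yne | COC(OC)C#CO[Si](C(C)C)(C(C)C)C(C)C | intermediate (key-step precursor)

17 | vinylketene, 3-benzyloxy-2-(U-4β-yl)buta-1,3-dien-1-one | O=C(O[C@@H]1[C@@H](C(=C=O)C(OCc5ccccc5)=C)c2c(OCc5ccccc5)cc(OCc5ccccc5)cc2O[C@@H]1c1ccc(OCc5ccccc5)c(OCc5ccccc5)c1)c1cc(OCc5ccccc5)c(OCc5ccccc5)c(OCc5ccccc5)c1 | intermediate (not isolated)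

18 | vinylcyclobutenone, 4-(1-benzyloxyethenyl)-2-(dimethoxymethyl)-3-(triisopropylsilyloxy)-4-(U-4β-yl)cyclobut-2-enone (ring carbon 4 unspecified) | O=C(O[C@@H]1[C@@H](C2(C(OCc5ccccc5)=C)C(=O)C(C(OC)OC)=C2O[Si](C(C)C)(C(C)C)C(C)C)c2c(OCc5ccccc5)cc(OCc5ccccc5)cc2O[C@@H]1c1ccc(OCc5ccccc5)c(OCc5ccccc5)c1)c1cc(OCc5ccccc5)c(OCc5ccccc5)c(OCc5ccccc5)c1 | intermediate (not isolated)

19 | dienylketene, 5-benzyloxy-2-(dimethoxymethyl)-3-(triisopropylsilyloxy)-4-(U-4β-yl)hexa-1,3,5-trien-1-one | O=C(O[C@@H]1[C@@H](C(C(OCc5ccccc5)=C)=C(O[Si](C(C)C)(C(C)C)C(C)C)C(=C=O)C(OC)OC)c2c(OCc5ccccc5)cc(OCc5ccccc5)cc2O[C@@H]1c1ccc(OCc5ccccc5)c(OCc5ccccc5)c1)c1cc(OCc5ccccc5)c(OCc5ccccc5)c(OCc5ccccc5)c1 | intermediate (not isolated)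

20 | cyclohexadienone, 5-benzyloxy-2-(dimethoxymethyl)-3-(triisopropylsilyloxy)-4-(U-4β-yl)cyclohexa-2,4-dien-1-one | O=C(O[C@@H]1[C@@H](C2=C(OCc5ccccc5)CC(=O)C(C(OC)OC)=C2O[Si](C(C)C)(C(C)C)C(C)C)c2c(OCc5ccccc5)cc(OCc5ccccc5)cc2O[C@@H]1c1ccc(OCc5ccccc5)c(OCc5ccccc5)c1)c1cc(OCc5ccccc5)c(OCc5ccccc5)c(OCc5ccccc5)c1 | intermediate (not isolated)

21 | 5-benzyloxy-2-(dimethoxymethyl)-3-(triisopropylsilyloxy)-4-(U-4β-yl)phenol (ring A of M: free O1–H, acetal carbon is the future C4, O5 silyl, O7 benzyl) | O=C(O[C@@H]1[C@@H](c2c(OCc5ccccc5)cc(O)c(C(OC)OC)c2O[Si](C(C)C)(C(C)C)C(C)C)c2c(OCc5ccccc5)cc(OCc5ccccc5)cc2O[C@@H]1c1ccc(OCc5ccccc5)c(OCc5ccccc5)c1)c1cc(OCc5ccccc5)c(OCc5ccccc5)c(OCc5ccccc5)c1 | intermediate (key-step product)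

22 | 3,4-bis(benzyloxy)benzaldehyde | O=Cc1ccc(OCc5ccccc5)c(OCc5ccccc5)c1 | starting material

23 | 1,2-bis(benzyloxy)-4-ethynylbenzene | C#Cc1ccc(OCc5ccccc5)c(OCc5ccccc5)c1 | intermediate

24 | (Z)-2-[3,4-bis(benzyloxy)phenyl]ethenyl 3,4,5-tris(benzyloxy)benzoate | O=C(O/C=C\c1ccc(OCc5ccccc5)c(OCc5ccccc5)c1)c1cc(OCc5ccccc5)c(OCc5ccccc5)c(OCc5ccccc5)c1 | intermediate

25 | ortho-quinone methide, 3-benzyloxy-6-(methoxymethylidene)-5-(triisopropylsilyloxy)-4-(U-4β-yl)cyclohexa-2,4-dien-1-one | O=C(O[C@@H]1[C@@H](C2=C(O[Si](C(C)C)(C(C)C)C(C)C)C(=COC)C(=O)C=C2OCc5ccccc5)c2c(OCc5ccccc5)cc(OCc5ccccc5)cc2O[C@@H]1c1ccc(OCc5ccccc5)c(OCc5ccccc5)c1)c1cc(OCc5ccccc5)c(OCc5ccccc5)c(OCc5ccccc5)c1 | intermediate (not isolated)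

26 | U-(4β→6)-M dimer: 2α-[3,4-bis(benzyloxy)phenyl]-7-benzyloxy-4-methoxy-5-(triisopropylsilyloxy)-6-(U-4β-yl)chroman-3α-yl 3,4,5-tris(benzyloxy)benzoate (2,3-cis, C4 epimers) | O=C(O[C@@H]1[C@@H](c2c(OCc5ccccc5)cc3c(c2O[Si](C(C)C)(C(C)C)C(C)C)C(OC)[C@@H](OC(=O)c2cc(OCc5ccccc5)c(OCc5ccccc5)c(OCc5ccccc5)c2)[C@@H](c2ccc(OCc5ccccc5)c(OCc5ccccc5)c2)O3)c2c(OCc5ccccc5)cc(OCc5ccccc5)cc2O[C@@H]1c1ccc(OCc5ccccc5)c(OCc5ccccc5)c1)c1cc(OCc5ccccc5)c(OCc5ccccc5)c(OCc5ccccc5)c1 | intermediate

27 | protected trimer U-(4β→6)-M-(4β→8)-L, twenty benzyl ethers, 5-O-triisopropylsilyl on M | O=C(O[C@@H]1[C@@H](c2c(OCc5ccccc5)cc3c(c2O[Si](C(C)C)(C(C)C)C(C)C)[C@H](c2c(OCc5ccccc5)cc(OCc5ccccc5)c4c2O[C@H](c2ccc(OCc5ccccc5)c(OCc5ccccc5)c2)[C@H](OC(=O)c2cc(OCc5ccccc5)c(OCc5ccccc5)c(OCc5ccccc5)c2)C4)[C@@H](OC(=O)c2cc(OCc5ccccc5)c(OCc5ccccc5)c(OCc5ccccc5)c2)[C@@H](c2ccc(OCc5ccccc5)c(OCc5ccccc5)c2)O3)c2c(OCc5ccccc5)cc(OCc5ccccc5)cc2O[C@@H]1c1ccc(OCc5ccccc5)c(OCc5ccccc5)c1)c1cc(OCc5ccccc5)c(OCc5ccccc5)c(OCc5ccccc5)c1 | intermediate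

28 | icosa-O-benzyl trimer with free 5-hydroxyl on M | O=C(O[C@@H]1[C@@H](c2c(OCc5ccccc5)cc3c(c2O)[C@H](c2c(OCc5ccccc5)cc(OCc5ccccc5)c4c2O[C@H](c2ccc(OCc5ccccc5)c(OCc5ccccc5)c2)[C@H](OC(=O)c2cc(OCc5ccccc5)c(OCc5ccccc5)c(OCc5ccccc5)c2)C4)[C@@H](OC(=O)c2cc(OCc5ccccc5)c(OCc5ccccc5)c(OCc5ccccc5)c2)[C@@H](c2ccc(OCc5ccccc5)c(OCc5ccccc5)c2)O3)c2c(OCc5ccccc5)cc(OCc5ccccc5)cc2O[C@@H]1c1ccc(OCc5ccccc5)c(OCc5ccccc5)c1)c1cc(OCc5ccccc5)c(OCc5ccccc5)c(OCc5ccccc5)c1 | intermediate

29 | epicatechin 3-O-gallate-(4β→6)-epicatechin 3-O-gallate-(4β→8)-epicatechin 3-O-gallate, CNP0183218.1 | O=C(O[C@@H]1[C@@H](c2c(O)cc3c(c2O)[C@H](c2c(O)cc(O)c4c2O[C@H](c2ccc(O)c(O)c2)[C@H](OC(=O)c2cc(O)c(O)c(O)c2)C4)[C@@H](OC(=O)c2cc(O)c(O)c(O)c2)[C@@H](c2ccc(O)c(O)c2)O3)c2c(O)cc(O)cc2O[C@@H]1c1ccc(O)c(O)c1)c1cc(O)c(O)c(O)c1 | target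

## Step count and least certain steps

Total: 16 steps. Longest linear sequence: 11 steps (1 → 2 → 5 → 6 → 10 → 12 → 13 → 21 → 26 → 27 → 28 → 29; steps 1, 3, 4, 6, 7, 8, 10, 13, 14, 15, 16).

**Step 10 (key step, proposed new method).**
- What may go wrong: slow electrocyclic opening of the donor-stabilised cyclobutenone, so that temperatures are needed at which the vinylketene dimerises or acylates the product phenol; steric retardation of the ketene–alkyne union by the large C2 substituent; thermal loss of methanol from the phenol acetal.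
- Fallback with known chemistry, setting out from 6 and 4 and returning to the route at 29: ring A of M is not built but taken from the chiral pool with C8 capped. Bromination of 6 (N-bromosuccinimide, CH2Cl2, −78 °C → rt) should give the 8-bromo ether F1. Exchange of its C4 ether for a thioether (2,6-dimethylbenzenethiol, BF3·OEt2, −78 °C) gives the 8-bromo 4β-arylthio unit F2, whose only free ring A position is C6. TMSOTf-mediated reaction of 6 with F2 (hard activation leaves the thioether untouched) gives the (4β→6) dimer F3. Thiophilic activation of F3 (N-iodosuccinimide, −78 °C) in the presence of 4 gives the 8-bromo perbenzylated trimer F4 (identical with A4). Hydrogenolysis (H2, Pd(OH)2/C, Et3N) removes the bromine and all benzyl groups to give 29.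

**Step 13 (proposed new method).**
- What may go wrong: poor facial selectivity, because the chiral anion has no second binding point on the alkene; loss of the cis relation through a stepwise path via a long-lived benzylic cation, possibly trapped by the neighbouring ester carbonyl; reversed regiochemistry; acyl transfer from the enol ester to the phenol; Friedel–Crafts oligomerisation of the quinone methide with the electron-rich rings.
- Fallback with known reaction types, setting out from 21 and 4 and returning at 27 (the logic of alternative 3): mild acid (pyridinium p-toluenesulfonate, CH2Cl2, −20 °C, one equivalent of 4) should arylate the acetal carbon with C8 of 4 to give the ortho-hydroxybenzhydryl methyl ether F5. trans-Hydroboration of 23 with catecholborane ([Rh(cod)Cl]2, P(i-Pr)3, Et3N) and ethanolysis gives the diethyl (Z)-styrylboronate F6. A chiral 3,3'-dibromo-BINOL catalyst then mediates conjugate addition of F6 to the quinone methide released from F5, setting C4 and giving the (Z)-cinnamyl phenol F7. Dioxirane epoxidation on the alkene face anti to ring A (allylic strain, reinforced if needed by a Shi-type ketone with KHSO5), followed by a trace of camphorsulfonic acid, lets O1 open the cis-epoxide at benzylic C2 with inversion to give the 3-hydroxy trimer F8. Steglich esterification of F8 with 3 gives 27.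

**Step 6.**
- What may go wrong: protodestannylation or hydration of the ynol ether by the Lewis acid, loss of the ethyl group from the intermediate ketene-oxonium ion, and self-condensation of the C4 cation with ring A of a second molecule.
- Fallback, setting out from 6 and returning at 12: TMSOTf-mediated substitution with 1,1-bis(trimethylsilyloxy)ethene gives the 4β-acetic acid F9. Its acid chloride (oxalyl chloride), treated with Et3N in the presence of excess 7, forms the monosubstituted ketene, which adds to 7 to give the 3-ethoxy-4-(U-4β-yl)cyclobut-2-enone F10. The same mild acid hydrolysis as in step 7 converts F10 into 12, because the dione is symmetrical.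

**Step 14.**
- What may go wrong: slow capture of the C4 cation because of shielding by the neighbouring silyl ether, leading to elimination towards the flav-3-ene or attack by the substrate's own rings; acid-induced scission or scrambling of the existing U–M bond; attack through C6 of 4.
- Fallback, setting out from 26 and returning at 27: thiolysis (benzyl mercaptan, BF3·OEt2, −40 °C) gives the 4β-benzylthio dimer F11, which is activated under nearly neutral conditions with AgBF4 (THF, 0 °C) in the presence of 4 to give 27.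

## Further compounds

F1 | step 10 | 8-bromo-4β-(2-ethoxyethoxy)-5,7,3',4'-tetra-O-benzylepicatechin 3-O-[3,4,5-tris(benzyloxy)benzoate] | O=C(O[C@@H]1[C@@H](OCCOCC)c2c(OCc5ccccc5)cc(OCc5ccccc5)c(Br)c2O[C@@H]1c1ccc(OCc5ccccc5)c(OCc5ccccc5)c1)c1cc(OCc5ccccc5)c(OCc5ccccc5)c(OCc5ccccc5)c1

F2 | step 10 | 8-bromo-4β-(2,6-dimethylphenylthio)-5,7,3',4'-tetra-O-benzylepicatechin 3-O-[3,4,5-tris(benzyloxy)benzoate] | O=C(O[C@@H]1[C@@H](Sc2c(C)cccc2C)c2c(OCc5ccccc5)cc(OCc5ccccc5)c(Br)c2O[C@@H]1c1ccc(OCc5ccccc5)c(OCc5ccccc5)c1)c1cc(OCc5ccccc5)c(OCc5ccccc5)c(OCc5ccccc5)c1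

F3 | step 10 | U-(4β→6) dimer with 8-bromo and 4β-(2,6-dimethylphenylthio) groups on M, perbenzylated, both units 3-O-galloylated | O=C(O[C@@H]1[C@@H](c2c(OCc5ccccc5)c(Br)c3c(c2OCc5ccccc5)[C@H](Sc2c(C)cccc2C)[C@@H](OC(=O)c2cc(OCc5ccccc5)c(OCc5ccccc5)c(OCc5ccccc5)c2)[C@@H](c2ccc(OCc5ccccc5)c(OCc5ccccc5)c2)O3)c2c(OCc5ccccc5)cc(OCc5ccccc5)cc2O[C@@H]1c1ccc(OCc5ccccc5)c(OCc5ccccc5)c1)c1cc(OCc5ccccc5)c(OCc5ccccc5)c(OCc5ccccc5)c1

F4 | step 10 | perbenzylated trimer with bromine at C8 of M | O=C(O[C@@H]1[C@@H](c2c(OCc5ccccc5)c(Br)c3c(c2OCc5ccccc5)[C@H](c2c(OCc5ccccc5)cc(OCc5ccccc5)c4c2O[C@H](c2ccc(OCc5ccccc5)c(OCc5ccccc5)c2)[C@H](OC(=O)c2cc(OCc5ccccc5)c(OCc5ccccc5)c(OCc5ccccc5)c2)C4)[C@@H](OC(=O)c2cc(OCc5ccccc5)c(OCc5ccccc5)c(OCc5ccccc5)c2)[C@@H](c2ccc(OCc5ccccc5)c(OCc5ccccc5)c2)O3)c2c(OCc5ccccc5)cc(OCc5ccccc5)cc2O[C@@H]1c1ccc(OCc5ccccc5)c(OCc5ccccc5)c1)c1cc(OCc5ccccc5)c(OCc5ccccc5)c(OCc5ccccc5)c1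

F5 | step 13 | ortho-hydroxybenzhydryl methyl ether: ring A of 21 with its acetal carbon bearing methoxy and C8 of unit L (benzhydryl carbon unspecified) | O=C(O[C@@H]1[C@@H](c2c(OCc5ccccc5)cc(O)c(C(OC)c3c(OCc5ccccc5)cc(OCc5ccccc5)c4c3O[C@H](c3ccc(OCc5ccccc5)c(OCc5ccccc5)c3)[C@H](OC(=O)c3cc(OCc5ccccc5)c(OCc5ccccc5)c(OCc5ccccc5)c3)C4)c2O[Si](C(C)C)(C(C)C)C(C)C)c2c(OCc5ccccc5)cc(OCc5ccccc5)cc2O[C@@H]1c1ccc(OCc5ccccc5)c(OCc5ccccc5)c1)c1cc(OCc5ccccc5)c(OCc5ccccc5)c(OCc5ccccc5)c1

F6 | step 13 | diethyl (Z)-2-[3,4-bis(benzyloxy)phenyl]ethenylboronate | CCOB(OCC)/C=C\c1ccc(OCc5ccccc5)c(OCc5ccccc5)c1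

F7 | step 13 | (Z)-cinnamyl phenol: ring A of M with free O1–H, 5-O-triisopropylsilyl, U at C6, and C4 bearing unit L and the (Z)-2-arylethenyl group | O=C(O[C@@H]1[C@@H](c2c(OCc5ccccc5)cc(O)c([C@H](c3c(OCc5ccccc5)cc(OCc5ccccc5)c4c3O[C@H](c3ccc(OCc5ccccc5)c(OCc5ccccc5)c3)[C@H](OC(=O)c3cc(OCc5ccccc5)c(OCc5ccccc5)c(OCc5ccccc5)c3)C4)/C=C\c3ccc(OCc5ccccc5)c(OCc5ccccc5)c3)c2O[Si](C(C)C)(C(C)C)C(C)C)c2c(OCc5ccccc5)cc(OCc5ccccc5)cc2O[C@@H]1c1ccc(OCc5ccccc5)c(OCc5ccccc5)c1)c1cc(OCc5ccccc5)c(OCc5ccccc5)c(OCc5ccccc5)c1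

F8 | step 13 | protected trimer with free C3 hydroxyl and 5-O-triisopropylsilyl on M | O=C(O[C@@H]1[C@@H](c2c(OCc5ccccc5)cc3c(c2O[Si](C(C)C)(C(C)C)C(C)C)[C@H](c2c(OCc5ccccc5)cc(OCc5ccccc5)c4c2O[C@H](c2ccc(OCc5ccccc5)c(OCc5ccccc5)c2)[C@H](OC(=O)c2cc(OCc5ccccc5)c(OCc5ccccc5)c(OCc5ccccc5)c2)C4)[C@@H](O)[C@@H](c2ccc(OCc5ccccc5)c(OCc5ccccc5)c2)O3)c2c(OCc5ccccc5)cc(OCc5ccccc5)cc2O[C@@H]1c1ccc(OCc5ccccc5)c(OCc5ccccc5)c1)c1cc(OCc5ccccc5)c(OCc5ccccc5)c(OCc5ccccc5)c1

F9 | step 6 | 2-(U-4β-yl)acetic acid | O=C(O[C@@H]1[C@@H](CC(=O)O)c2c(OCc5ccccc5)cc(OCc5ccccc5)cc2O[C@@H]1c1ccc(OCc5ccccc5)c(OCc5ccccc5)c1)c1cc(OCc5ccccc5)c(OCc5ccccc5)c(OCc5ccccc5)c1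

F10 | step 6 | 3-ethoxy-4-(U-4β-yl)cyclobut-2-enone (ring carbon 4 unspecified) | O=C(O[C@@H]1[C@@H](C2C(=O)C=C2OCC)c2c(OCc5ccccc5)cc(OCc5ccccc5)cc2O[C@@H]1c1ccc(OCc5ccccc5)c(OCc5ccccc5)c1)c1cc(OCc5ccccc5)c(OCc5ccccc5)c(OCc5ccccc5)c1

F11 | step 14 | 4β-benzylthio analogue of 26 | O=C(O[C@@H]1[C@@H](c2c(OCc5ccccc5)cc3c(c2O[Si](C(C)C)(C(C)C)C(C)C)[C@H](SCc2ccccc2)[C@@H](OC(=O)c2cc(OCc5ccccc5)c(OCc5ccccc5)c(OCc5ccccc5)c2)[C@@H](c2ccc(OCc5ccccc5)c(OCc5ccccc5)c2)O3)c2c(OCc5ccccc5)cc(OCc5ccccc5)cc2O[C@@H]1c1ccc(OCc5ccccc5)c(OCc5ccccc5)c1)c1cc(OCc5ccccc5)c(OCc5ccccc5)c(OCc5ccccc5)c1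

A1 | alternative 1 | 4-aryl-3,4-dihydrocoumarin carrying U at C6 and L at C4 (3-O-tert-butyldimethylsilyl on U and L) | CC(C)(C)[Si](C)(C)O[C@@H]1[C@@H](c2c(OCc5ccccc5)cc3c(c2OCc5ccccc5)[C@H](c2c(OCc5ccccc5)cc(OCc5ccccc5)c4c2O[C@H](c2ccc(OCc5ccccc5)c(OCc5ccccc5)c2)[C@H](O[Si](C)(C)C(C)(C)C)C4)CC(=O)O3)c2c(OCc5ccccc5)cc(OCc5ccccc5)cc2O[C@@H]1c1ccc(OCc5ccccc5)c(OCc5ccccc5)c1

A2 | alternative 1 | 3,5-bis(benzyloxy)-4-(3-O-tert-butyldimethylsilyl-5,7,3',4'-tetra-O-benzylepicatechin-4β-yl)phenol | CC(C)(C)[Si](C)(C)O[C@@H]1[C@@H](c2c(OCc5ccccc5)cc(O)cc2OCc5ccccc5)c2c(OCc5ccccc5)cc(OCc5ccccc5)cc2O[C@@H]1c1ccc(OCc5ccccc5)c(OCc5ccccc5)c1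

A3 | alternative 1 | (E)-3-(3-O-tert-butyldimethylsilyl-5,7,3',4'-tetra-O-benzylepicatechin-8-yl)-1-(3,5-dimethylpyrazol-1-yl)prop-2-en-1-one | O=C(/C=C/c2c(OCc5ccccc5)cc(OCc5ccccc5)c4c2O[C@H](c2ccc(OCc5ccccc5)c(OCc5ccccc5)c2)[C@H](O[Si](C)(C)C(C)(C)C)C4)n1nc(C)cc1C

A4 | alternative 2 | perbenzylated target with bromine at C8 of M | O=C(O[C@@H]1[C@@H](c2c(OCc5ccccc5)c(Br)c3c(c2OCc5ccccc5)[C@H](c2c(OCc5ccccc5)cc(OCc5ccccc5)c4c2O[C@H](c2ccc(OCc5ccccc5)c(OCc5ccccc5)c2)[C@H](OC(=O)c2cc(OCc5ccccc5)c(OCc5ccccc5)c(OCc5ccccc5)c2)C4)[C@@H](OC(=O)c2cc(OCc5ccccc5)c(OCc5ccccc5)c(OCc5ccccc5)c2)[C@@H](c2ccc(OCc5ccccc5)c(OCc5ccccc5)c2)O3)c2c(OCc5ccccc5)cc(OCc5ccccc5)cc2O[C@@H]1c1ccc(OCc5ccccc5)c(OCc5ccccc5)c1)c1cc(OCc5ccccc5)c(OCc5ccccc5)c(OCc5ccccc5)c1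

A5 | alternative 2 | perbenzylated M-(4β→8)-L dimer, both units 3-O-galloylated, with formyl at C6 and bromine at C8 of M | O=Cc2c(OCc5ccccc5)c(Br)c3c(c2OCc5ccccc5)[C@H](c2c(OCc5ccccc5)cc(OCc5ccccc5)c4c2O[C@H](c2ccc(OCc5ccccc5)c(OCc5ccccc5)c2)[C@H](OC(=O)c2cc(OCc5ccccc5)c(OCc5ccccc5)c(OCc5ccccc5)c2)C4)[C@@H](OC(=O)c2cc(OCc5ccccc5)c(OCc5ccccc5)c(OCc5ccccc5)c2)[C@@H](c2ccc(OCc5ccccc5)c(OCc5ccccc5)c2)O3

A6 | alternative 2 | 3,5-bis(benzyloxy)phenol | Oc1cc(OCc5ccccc5)cc(OCc5ccccc5)c1

A7 | alternative 3 | perbenzylated trimer with free C3 hydroxyl on M | O=C(O[C@@H]1[C@@H](c2c(OCc5ccccc5)cc3c(c2OCc5ccccc5)[C@H](c2c(OCc5ccccc5)cc(OCc5ccccc5)c4c2O[C@H](c2ccc(OCc5ccccc5)c(OCc5ccccc5)c2)[C@H](OC(=O)c2cc(OCc5ccccc5)c(OCc5ccccc5)c(OCc5ccccc5)c2)C4)[C@@H](O)[C@@H](c2ccc(OCc5ccccc5)c(OCc5ccccc5)c2)O3)c2c(OCc5ccccc5)cc(OCc5ccccc5)cc2O[C@@H]1c1ccc(OCc5ccccc5)c(OCc5ccccc5)c1)c1cc(OCc5ccccc5)c(OCc5ccccc5)c(OCc5ccccc5)c1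

A8 | alternative 3 | (Z)-cinnamyl phenol tert-butyldimethylsilyl ether: ring A of M with O1 silylated, 5,7-bis(benzyloxy), U at C6, and C4 bearing unit L and the (Z)-2-arylethenyl group | O=C(O[C@@H]1[C@@H](c2c(OCc5ccccc5)cc(O[Si](C)(C)C(C)(C)C)c([C@H](c3c(OCc5ccccc5)cc(OCc5ccccc5)c4c3O[C@H](c3ccc(OCc5ccccc5)c(OCc5ccccc5)c3)[C@H](OC(=O)c3cc(OCc5ccccc5)c(OCc5ccccc5)c(OCc5ccccc5)c3)C4)/C=C\c3ccc(OCc5ccccc5)c(OCc5ccccc5)c3)c2OCc5ccccc5)c2c(OCc5ccccc5)cc(OCc5ccccc5)cc2O[C@@H]1c1ccc(OCc5ccccc5)c(OCc5ccccc5)c1)c1cc(OCc5ccccc5)c(OCc5ccccc5)c(OCc5ccccc5)c1
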